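## Analysis of the target

The target is a C15 dibromide in which three rings meet at one quaternary carbon, C1. Ring A is a cyclohexene (C1, the methyl- and oxygen-bearing C2, the CHBr carbon C3, vinylic C4, the bromoalkene carbon C5, the gem-dimethyl carbon C6). Ring B is an oxetane (C1, C2, the ring oxygen, the acetal carbon C7). Ring C is a tetrahydrofuran (C1, C7, the second acetal oxygen, the isopropenyl-bearing C9, the methylene C8). There are five stereocentres. C1, C2 and C7 are locked together by the cis fusion of ring B to rings A and C, so once C7 and the C2 oxygen are on the same face of ring A, C7 can have only one configuration. C9 (R) is independent and places the isopropenyl group on the face of ring C away from the oxetane; C3 is independent and carries bromine trans to the C2–O bond and cis to the C2 methyl. The oxetane acetal is strained and acid-labile, the secondary allylic bromide at C3 ionises easily, and the isopropenyl group must survive every oxidant. The difficulty lies in C1, which is flanked by two fully substituted carbons (C2 and C6), and in the four-membered acetal, which cannot be formed by equilibrium acetalisation. The strategy rests on the 1,4-relation of the C2 oxygen and the bromine-bearing C5 across C3 and C4: a C2=C3–C4=C5 cyclohexadiene can take both heteroatom positions from one molecule of dioxygen, C5 arriving as the carbonyl from which both bromines are later placed.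

## Retrosynthetic reasoning

**Both C–Br bonds (18 from 16 and 15).** The bromines are removed last because the allylic bromide tolerates little further chemistry. Hydrazone 16 of enone 15 is the precursor: oxidation gives diazo compound 17, and bromination at C5 with loss of nitrogen lets the second bromide enter at the allyl terminus C3. Enone 15 has no free hydroxyl to intercept the cationic intermediate and no enolisable hydrogen (C6 and C2 are fully substituted). The forward reaction has to condense hydrazine with a hindered ketone and deliver bromide to C3 on the face opposite the oxetane oxygen.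

**The oxetane C7–O bond (15 from 14).** Ring B is opened at the acetal bond, giving lactol 14 with a cis tertiary hydroxyl at C2. Cutting here leaves the C2–O bond, which the key step makes, untouched. Acid-catalysed closure is not an option because ring strain makes the acetal far less stable than lactol plus water. The forward step must therefore be an irreversible dehydration that turns the lactol hydroxyl into a leaving group under non-acidic conditions.

**Ring C and the ring A oxidation pattern (14 from 12 via 13; 12 from 11).** The lactol is the closed form of dihydroxy aldehyde 13, obtained by desilylation of 12. The γ-hydroxy enone of 12 is the base-induced isomer of endoperoxide 11: only C5 carries a bridgehead hydrogen, so C5 becomes the ketone and C2 keeps its oxygen as a tertiary alcohol. The C7 alcohol is oxidised before the base step (11 from 10) so that no primary hydroxyl is present to add to the enone at C3.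

**The two C–O bonds at C2 and C5 (10 from 9).** This is the key disconnection. Removing dioxygen from 10 gives cyclohexadiene 9. It is made here because one reagent supplies the future oxetane oxygen and the carbonyl for both bromines, and because the free hydroxymethyl group of 9 can steer the reagent to the face that the oxetane later requires.

**Functional-group changes (9 from 8 from 7).** The hydroxymethyl group comes from reduction of the C1 ester. The C9 hydroxyl is silylated first, which makes that arm bulky and stops it from hydrogen bonding to the oxidant.

**C9 stereocentre and the C9–isopropenyl bond (7 from 6 from 4 and 5).** The allylic alcohol is traced to enone 6 by catalyst-controlled reduction, and 6 to Weinreb amide 4 and Grignard reagent 5. C1 is racemic at this point, so reduction gives two diastereomers with the same C9 configuration; they are separated, and this is where the absolute configuration of C1 is secured.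

**The C1–C8 bond (4 from 1 and 2).** The quaternary centre is made by alkylating the fully conjugated trienolate 3 of ethyl safranate 1 at C1 with the SN2-activated bromoacetamide 2. A small, activated electrophile is chosen because C1 lies between C2 and C6; a β-branched, β-oxygenated alkyl halide carrying C9 would be too slow at this position.

## Alternatives that were turned down

**Alternative 1:** The bond between C1 and C2 is cut. In the forward step a copper hydride reagent reduces the butenolide of A1 at C8, and the copper enolate adds through C1 to the tethered methyl ketone, closing ring A as the β-hydroxy lactone A2. In its favour, the C9 stereocentre of the butenolide directs C1 and the chelated aldol places the C2 oxygen cis to the lactone carbonyl, so C1 and C2 are set without a resolution. On this point it is stronger than the chosen route, which separates C1 epimers. Against it, the aldol joins a fully substituted enolate carbon to a ketone beside the gem-dimethyl carbon and is reversible at the copper alkoxide stage. A2 also has ring A in the wrong oxidation pattern (C3–C4 saturated, C5 as a dioxolane), so ketal removal, dehydrogenation and lactone-to-lactol reduction beside a ketone must precede the same hydrazone endgame. A1 itself, an α-tert-alkyl butenolide, needs a long synthesis. The chosen route obtains C2–O, C5=O and C3=C4 from dioxygen with no redox corrections on ring A.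

**Alternative 2:** Ring B is cut at C1–C2 and C7–O in a [2+2] sense. Irradiation near 300 nm of the furan ketone A3 would join the carbonyl carbon to furan C3 and the carbonyl oxygen to furan C2, giving A4 with rings A and B closed. In its favour, the strained acetal forms under neutral photochemical conditions. Here it is stronger than the chosen route, which has to force a dehydrative closure. Against it, the aliphatic ketone has a γ-hydrogen on the silyloxy-bearing carbon, so γ-hydrogen abstraction and cleavage compete. The only stereocentre present (C5, later destroyed) must control three new centres from two bonds away. A4 lacks the isopropenyl group, so C9 must be built on the enol ether C8=C9 with the acid-labile acetal already in place, and ring A still needs oxidation and dehydrogenation. The chosen route has C9 from step 3 and forms the acetal two steps before the end.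

**Alternative 3:** The C2–C3 bond and the C3–O bond of an epoxide are cut. A lithium amide would convert the allylic sulfonium salt A5 to its ylide, which adds to the acetyl group on C1 and closes the vinyl epoxide A6. In its favour, the vinyl bromide is already present, and opening the epoxide with bromide at allylic C3 would place bromine trans to the C2 oxygen by inversion. That control of C3 is better than the cation capture of the chosen route. Against it, the ylide can form at an S-methyl group and undergo a [2,3] shift, or attack through its bromine-bearing carbon. The acetyl group on a quaternary lactone α-carbon is hindered and open to retro-Claisen cleavage. Nothing fixes the face of carbonyl addition, that is, C2 relative to C1. A5 needs a long synthesis (quaternary C1 related to C9, E-bromoalkene), and the later trans-bromohydrin recloses to the epoxide with any base during lactol and acetal formation. The chosen route fixes the C1/C2 relation with a directing hydroxyl and reaches its precursor in five steps.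

Key step: step 6

Assumption: ring A atoms keep the labels C1–C6 of the analysis in every intermediate. Commercial ethyl safranate may contain its 2,4-diene isomer, which enters the same trienolate in step 1.

## Route

**Step 1**
Reactants: 1 ethyl safranate (ethyl 2,6,6-trimethylcyclohexa-1,3-diene-1-carboxylate); 2 2-bromo-N-methoxy-N-methylacetamide
Product: 4 racemic ethyl 1-{2-[methoxy(methyl)amino]-2-oxoethyl}-2,6,6-trimethylcyclohexa-2,4-diene-1-carboxylate, via potassium trienolate 3 (not isolated)
Conditions: KN(SiMe3)2 (1.05 equiv), THF, −78 → 0 °C, 30 min; then 2, −78 → −20 °C
Reagents that add atoms: none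
Why: Deconjugative α-alkylation of an extended ester enolate: loss of a C5 proton gives the cyclohexadienyl-type trienolate, and the amide base/amine pair lets the enolate mixture settle to this fully conjugated anion and not the cross-conjugated one from the C2 methyl. The potassium enolate reacts at C1, the carbon next to the carboxylate, with the SN2-activated α-bromo amide; C1 is formed racemic.

**Step 2**
Reactants: 4 racemic Weinreb amide ester; 5 isopropenylmagnesium bromide
Product: 6 racemic ethyl 2,6,6-trimethyl-1-(3-methyl-2-oxobut-3-en-1-yl)cyclohexa-2,4-diene-1-carboxylate
Conditions: THF, −20 → 0 °C; aq NH4Cl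
Reagents that add atoms: none
Why: Weinreb ketone synthesis; the chelated tetrahedral adduct prevents over-addition, and the ester on the doubly flanked C1 is too hindered to compete.

**Step 3**
Reactants: 6 racemic enone ester
Product: 7 ethyl (1R)-1-[(2R)-2-hydroxy-3-methylbut-3-en-1-yl]-2,6,6-trimethylcyclohexa-2,4-diene-1-carboxylate
Conditions: (S)-Me-CBS [(S)-1-methyl-3,3-diphenyltetrahydro-1H,3H-pyrrolo[1,2-c][1,3,2]oxazaborole] (20 mol %), catecholborane, toluene, −78 °C; MeOH; chromatographic separation of the C1 epimers
Reagents that add atoms: none
Why: Corey–Bakshi–Shibata reduction with the isopropenyl group as the large substituent should give the (R)-carbinol at C9 from both enantiomers of 6. The (1R,2′R) and (1S,2′R) diastereomers are separated and only the former is carried on, which fixes C1; the hindered ester should not lactonise before step 4.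

**Step 4**
Reactants: 7 hydroxy ester
Product: 8 ethyl (1R)-1-[(2R)-2-(tert-butyldimethylsilyloxy)-3-methylbut-3-en-1-yl]-2,6,6-trimethylcyclohexa-2,4-diene-1-carboxylate
Conditions: TBSCl, imidazole, DMF, rt
Reagents that add atoms: tert-butyldimethylsilyl chloride, CC(C)(C)[Si](C)(C)Cl
Why: Standard silylation of a secondary alcohol; it removes the C9 hydroxyl as a hydrogen-bond donor and makes this arm the bulkier substituent at C1.

**Step 5**
Reactants: 8 silyl ether ester
Product: 9 [(1R)-1-[(2R)-2-(tert-butyldimethylsilyloxy)-3-methylbut-3-en-1-yl]-2,6,6-trimethylcyclohexa-2,4-dien-1-yl]methanol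
Conditions: LiAlH4, THF, 0 °C → rt
Reagents that add atoms: none
Why: Hydride reduction of a hindered, non-enolisable ester to the neopentyl alcohol; diene and silyl ether are inert.

**Step 6 (key step)**
Reactants: 9 dienyl carbinol
Product: 10 [(1R,4S,7R)-7-[(2R)-2-(tert-butyldimethylsilyloxy)-3-methylbut-3-en-1-yl]-1,8,8-trimethyl-2,3-dioxabicyclo[2.2.2]oct-5-en-7-yl]methanol (peroxide bridge on the face of the hydroxymethyl group)
Conditions: O2, 5,10,15,20-tetraphenylporphyrin (1 mol %), visible light (white LED), CH2Cl2, −78 °C
Reagents that add atoms: dioxygen, O=O
Why: The excited porphyrin sensitises dioxygen to its singlet state, which adds across C2 and C5 of the ring-locked s-cis diene in a concerted suprafacial [4+2] cycloaddition, forming both C–O bonds and the C3=C4 alkene. The closest known reaction is the photooxygenation of cyclohexa-1,3-dienes to 2,3-dioxabicyclo[2.2.2]oct-5-enes, as in the α-terpinene to ascaridole conversion. The new six-membered 1,2-dioxine ring is closed by cycloaddition, both bonds in one step, bridging ring A. C2 and C5 become stereocentres; suprafacial addition fixes their mutual relation, and the diene face attacked fixes their relation to C1. The step needs attack on the face bearing the hydroxymethyl group, which is secured by hydrogen bonding of the free hydroxyl to the incoming oxygen in a non-donor solvent and by the larger silyloxyalkyl arm on the other face. The isopropenyl group is spared because ene reaction of a 1,1-disubstituted alkene is far slower, and cycloaddition is preferred over ene reaction at the C2 methyl in a cisoid ring diene. Low temperature preserves the endoperoxide.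

**Step 7**
Reactants: 10 endoperoxide alcohol
Product: 11 (1R,4S,7S)-7-[(2R)-2-(tert-butyldimethylsilyloxy)-3-methylbut-3-en-1-yl]-1,8,8-trimethyl-2,3-dioxabicyclo[2.2.2]oct-5-ene-7-carbaldehyde
Conditions: Dess–Martin periodinane, NaHCO3, CH2Cl2, 0 °C
Reagents that add atoms: none
Why: Dess–Martin oxidation of a hindered primary alcohol under buffered, non-reducing conditions that leave the O–O bond intact. Oxidising before the base step removes the hydroxyl that could add to the enone at C3 after step 8.

**Step 8**
Reactants: 11 endoperoxide aldehyde
Product: 12 (1S,2R)-1-[(2R)-2-(tert-butyldimethylsilyloxy)-3-methylbut-3-en-1-yl]-2-hydroxy-2,6,6-trimethyl-5-oxocyclohex-3-ene-1-carbaldehyde (C2 hydroxyl cis to the formyl group)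
Conditions: Et3N, CH2Cl2, 0 °C → rt
Reagents that add atoms: none
Why: Kornblum–DeLaMare rearrangement: the amine removes the only bridgehead hydrogen (C5) with cleavage of the weak O–O bond, so C5 becomes the ketone and C2 keeps its oxygen with retention. The weak base and aprotic medium are chosen to avoid retro-aldol cleavage of the β-hydroxy aldehyde.

**Step 9**
Reactants: 12 silyloxy hydroxy enone aldehyde
Product: 14 spiro lactol (3R)-1,6-dihydroxy-6,10,10-trimethyl-3-(prop-1-en-2-yl)-2-oxaspiro[4.5]dec-7-en-9-one (anomer mixture; tertiary hydroxyl cis to the lactol carbon), via dihydroxy aldehyde 13 (not isolated)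
Conditions: HF·pyridine, pyridine, THF, 0 °C → rt
Reagents that add atoms: none
Why: Buffered fluoride desilylation avoids the basic conditions that would trigger retro-aldol cleavage; the freed C9 hydroxyl closes ring C on the aldehyde as the five-membered lactol (5-exo-trig hemiacetalisation).

**Step 10**
Reactants: 14 lactol
Product: 15 tricyclic oxetane acetal enone (rings A, B and C of the target with C3=C4–C5=O)
Conditions: PPh3, diisopropyl azodicarboxylate, 4 Å molecular sieves, THF, 0 °C → rt
Reagents that add atoms: none
Why: Mitsunobu cyclodehydration: the lactol hydroxyl is the only one that can be activated at phosphorus, and the cis tertiary C2 hydroxyl displaces the phosphine oxide at C7 (4-exo), as in known Mitsunobu closures of strained bicyclic oxetane acetals from 1,3-hydroxy lactols. The closure is irreversible and acid-free, which equilibrium acetalisation cannot be; both anomers converge, and C7 is fixed by the cis fusion.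

**Step 11**
Reactants: 15 tricyclic enone
Product: 16 hydrazone of 15 at C5
Conditions: N2H4·H2O, Et3N, EtOH, 60 °C
Reagents that add atoms: hydrazine hydrate, NN.O
Why: Condensation of hydrazine with the only carbonyl group; the basic medium spares the acetal, and the ring-locked s-trans enone cannot close to a pyrazoline.

**Step 12**
Reactants: 16 hydrazone
Product: 18 CNP0141320.1 (target dibromide), via vinyl diazo compound 17 (not isolated)
Conditions: CuBr2 (6 equiv), Et3N (3 equiv), 4 Å molecular sieves, MeCN, 0 °C
Reagents that add atoms: copper dibromide, [Cu+2].[Br-].[Br-]
Why: Divalent copper oxidises the hydrazone to diazo compound 17; bromination at the diazo carbon C5 and loss of N2 leave a bromine-substituted allyl cation that takes bromide at the distal terminus C3 and not at the crowded C5 (Barton-type hydrazone halogenation with allylic transposition). Bromide should approach C3 anti to the C2–O bond, away from the oxetane oxygen lone pairs; this is the least secure stereochemical element of the route.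

## Compound list

1 | ethyl safranate (ethyl 2,6,6-trimethylcyclohexa-1,3-diene-1-carboxylate) | CCOC(=O)C1=C(C)C=CCC1(C)C | starting material
2 | 2-bromo-N-methoxy-N-methylacetamide | BrCC(=O)N(C)OC | starting material
3 | potassium trienolate of 1 | CCOC([O-])=C1C(C)=CC=CC1(C)C.[K+] | intermediate (not isolated)
4 | racemic ethyl 1-{2-[methoxy(methyl)amino]-2-oxoethyl}-2,6,6-trimethylcyclohexa-2,4-diene-1-carboxylate | CCOC(=O)C1(CC(=O)N(C)OC)C(C)=CC=CC1(C)C | intermediate
5 | isopropenylmagnesium bromide | CC(=C)[Mg]Br | starting material
6 | racemic ethyl 2,6,6-trimethyl-1-(3-methyl-2-oxobut-3-en-1-yl)cyclohexa-2,4-diene-1-carboxylate | CCOC(=O)C1(CC(=O)C(C)=C)C(C)=CC=CC1(C)C | intermediate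
7 | ethyl (1R)-1-[(2R)-2-hydroxy-3-methylbut-3-en-1-yl]-2,6,6-trimethylcyclohexa-2,4-diene-1-carboxylate | C=C(C)[C@H](O)C[C@@]1(C(=O)OCC)C(C)=CC=CC1(C)C | intermediate
8 | ethyl (1R)-1-[(2R)-2-(tert-butyldimethylsilyloxy)-3-methylbut-3-en-1-yl]-2,6,6-trimethylcyclohexa-2,4-diene-1-carboxylate | C=C(C)[C@H](O[Si](C)(C)C(C)(C)C)C[C@@]1(C(=O)OCC)C(C)=CC=CC1(C)C | intermediate
9 | [(1R)-1-[(2R)-2-(tert-butyldimethylsilyloxy)-3-methylbut-3-en-1-yl]-2,6,6-trimethylcyclohexa-2,4-dien-1-yl]methanol | C=C(C)[C@H](O[Si](C)(C)C(C)(C)C)C[C@@]1(CO)C(C)=CC=CC1(C)C | intermediate
10 | [(1R,4S,7R)-7-[(2R)-2-(tert-butyldimethylsilyloxy)-3-methylbut-3-en-1-yl]-1,8,8-trimethyl-2,3-dioxabicyclo[2.2.2]oct-5-en-7-yl]methanol | C=C(C)[C@H](O[Si](C)(C)C(C)(C)C)C[C@@]1(CO)[C@@]2(C)C=C[C@H](OO2)C1(C)C | intermediate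
11 | (1R,4S,7S)-7-[(2R)-2-(tert-butyldimethylsilyloxy)-3-methylbut-3-en-1-yl]-1,8,8-trimethyl-2,3-dioxabicyclo[2.2.2]oct-5-ene-7-carbaldehyde | C=C(C)[C@H](O[Si](C)(C)C(C)(C)C)C[C@@]1(C=O)[C@@]2(C)C=C[C@H](OO2)C1(C)C | intermediate
12 | (1S,2R)-1-[(2R)-2-(tert-butyldimethylsilyloxy)-3-methylbut-3-en-1-yl]-2-hydroxy-2,6,6-trimethyl-5-oxocyclohex-3-ene-1-carbaldehyde | C=C(C)[C@H](O[Si](C)(C)C(C)(C)C)C[C@@]1(C=O)[C@](C)(O)C=CC(=O)C1(C)C | intermediate
13 | (1S,2R)-2-hydroxy-1-[(2R)-2-hydroxy-3-methylbut-3-en-1-yl]-2,6,6-trimethyl-5-oxocyclohex-3-ene-1-carbaldehyde | C=C(C)[C@H](O)C[C@@]1(C=O)[C@](C)(O)C=CC(=O)C1(C)C | intermediate (not isolated)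
14 | spiro lactol, (3R)-1,6-dihydroxy-6,10,10-trimethyl-3-(prop-1-en-2-yl)-2-oxaspiro[4.5]dec-7-en-9-one, anomer mixture, tertiary hydroxyl cis to the lactol carbon | C=C(C)[C@H]1C[C@@]2(C(O)O1)[C@](C)(O)C=CC(=O)C2(C)C | intermediate
15 | tricyclic oxetane acetal enone (target skeleton with C3=C4 and C5=O) | C=C(C)[C@H]1C[C@@]23[C@@H](O1)O[C@]2(C)C=CC(=O)C3(C)C | intermediate
16 | C5 hydrazone of 15 | C=C(C)[C@H]1C[C@@]23[C@@H](O1)O[C@]2(C)C=CC(=NN)C3(C)C | intermediate
17 | C5 diazo compound | C=C(C)[C@H]1C[C@@]23[C@@H](O1)O[C@]2(C)C=CC(=[N+]=[N-])C3(C)C | intermediate (not isolated)
18 | CNP0141320.1 (C9 R; bromine at C3 trans to the oxetane oxygen, cis to the C2 methyl) | C=C(C)[C@H]1C[C@@]23[C@@H](O1)O[C@]2(C)[C@@H](Br)C=C(Br)C3(C)C | target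

## Step count and least certain steps

Total step count: 12. Longest linear sequence: 12 steps, from ethyl safranate 1.

**Step 6 (key step).** The most likely failure is poor facial selectivity: oxygen adding on the face of the silyloxyalkyl arm gives the endoperoxide whose C2 oxygen is trans to C7 and cannot close the oxetane. A lesser concern is ene reaction at the C2 methyl. The fallback delivers the C2 oxygen by a metal-bound hydroxyl and sets out from 9. Homoallylic-hydroxyl-directed epoxidation (VO(acac)2, t-BuOOH) of the C2=C3 bond gives the epoxy alcohol F1 with the epoxide cis to the hydroxymethyl group. Opening of the vinyl epoxide with acetic acid under zerovalent palladium catalysis, Pd(PPh3)4, in the 1,4 sense gives the hydroxy acetate F2. Methanolysis (K2CO3, MeOH) gives the triol F3, and excess Dess–Martin periodinane oxidises both the C7 alcohol and the allylic C5 alcohol, rejoining the route at 12.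

**Step 12.** The most likely failure is poor or reversed facial selectivity in the capture of bromide at C3, since sterics (the C2 methyl) and electrostatics (the oxetane oxygen) pull in opposite directions and the allylic bromide can epimerise by ionisation. Slow hydrazone oxidation next to C6 is a second concern.

**Step 10.** The most likely failure is that the activated anomeric centre is captured by the hydrazinedicarboxylate anion, or the lactol alkoxide adds to the enone, faster than the hindered tertiary hydroxyl closes the four-membered ring. The fallback closes the oxetane at the alcohol oxidation level and forms the acetal by C–H oxidation; it sets out from 10. Mesylation (MsCl, pyridine) gives the mesylate F4, and Et3N effects the same Kornblum–DeLaMare rearrangement to the hydroxy enone mesylate F5. KOt-Bu closes the oxetane by intramolecular Williamson displacement to the oxetane enone silyl ether F6, and HF·pyridine frees the C9 alcohol F7. A Suárez hypoiodite reaction (PhI(OAc)2, I2, visible light) then generates the C9 alkoxy radical, which abstracts the C7 hydrogen through a six-membered transition state; oxidation of the resulting α-alkoxy radical and capture by the C9 oxygen closes ring C and rejoins the route at 15.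

**Step 1.** The most likely failure is proton transfer to the trienolate from the α-bromo amide, or slow substitution at the hindered C1 leading to attack through C3 or C5. The fallback uses a non-acidic allylic electrophile and sets C9 by epoxidation, so it also replaces the reduction of step 3 should that fail to discriminate its two substituents. It sets out from 1. The same potassium trienolate is alkylated with prenyl bromide to the prenyl ester F8. Shi epoxidation with the ketone enantiomer that gives the (R)-epoxide gives the epoxide F9. Isomerisation with diethylaluminium 2,2,6,6-tetramethylpiperidide to the isopropenyl carbinol, followed by separation of the C1 epimers, rejoins the route at 7.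

## Further compounds

F1 | step 6 | epoxy alcohol, C2–C3 epoxide of 9 cis to the hydroxymethyl group | C=C(C)[C@H](O[Si](C)(C)C(C)(C)C)C[C@@]1(CO)[C@]2(C)O[C@@H]2C=CC1(C)C
F2 | step 6 | hydroxy acetate, C2 hydroxyl and C5 acetate cis, C3=C4 alkene | C=C(C)[C@H](O[Si](C)(C)C(C)(C)C)C[C@@]1(CO)[C@](C)(O)C=C[C@H](OC(C)=O)C1(C)C
F3 | step 6 | triol, C7, C2 and C5 hydroxyls | C=C(C)[C@H](O[Si](C)(C)C(C)(C)C)C[C@@]1(CO)[C@](C)(O)C=C[C@H](O)C1(C)C
F4 | step 10 | mesylate of endoperoxide 10 | C=C(C)[C@H](O[Si](C)(C)C(C)(C)C)C[C@@]1(COS(C)(=O)=O)[C@@]2(C)C=C[C@H](OO2)C1(C)C
F5 | step 10 | hydroxy enone mesylate | C=C(C)[C@H](O[Si](C)(C)C(C)(C)C)C[C@@]1(COS(C)(=O)=O)[C@](C)(O)C=CC(=O)C1(C)C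
F6 | step 10 | oxetane enone silyl ether, rings A and B closed, C7 as CH2 | C=C(C)[C@H](O[Si](C)(C)C(C)(C)C)C[C@@]12CO[C@]1(C)C=CC(=O)C2(C)C
F7 | step 10 | oxetane enone alcohol, free C9 hydroxyl | C=C(C)[C@H](O)C[C@@]12CO[C@]1(C)C=CC(=O)C2(C)C
F8 | step 1 | racemic ethyl 2,6,6-trimethyl-1-(3-methylbut-2-en-1-yl)cyclohexa-2,4-diene-1-carboxylate | CCOC(=O)C1(CC=C(C)C)C(C)=CC=CC1(C)C
F9 | step 1 | ethyl 1-{[(2R)-3,3-dimethyloxiran-2-yl]methyl}-2,6,6-trimethylcyclohexa-2,4-diene-1-carboxylate, both C1 epimers | CCOC(=O)C1(C[C@H]2OC2(C)C)C(C)=CC=CC1(C)C
A1 | alternative 1 | butenolide methyl ketone, substrate of the reductive aldol | C=C(C)[C@H]1C=C(C(=O)O1)C(C)(C)C2(CCC(C)=O)OCCO2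
A2 | alternative 1 | bicyclic β-hydroxy lactone | C=C(C)[C@H]1C[C@@]2(C(=O)O1)[C@](C)(O)CCC3(OCCO3)C2(C)C
A3 | alternative 2 | 3-substituted furan with tethered methyl ketone | CC(=O)CC[C@H](O[Si](C)(C)C(C)(C)C)C(C)(C)c1ccoc1
A4 | alternative 2 | tricyclic oxetane acetal with residual enol ether | C1=C[C@@]23[C@@H](O1)O[C@]2(C)CC[C@H](O[Si](C)(C)C(C)(C)C)C3(C)C
A5 | alternative 3 | allylic dimethylsulfonium triflate with acetyl lactone | C=C(C)[C@H]1C[C@](C(C)=O)(C(=O)O1)C(C)(C)/C(Br)=C\C[S+](C)C.[O-]S(=O)(=O)C(F)(F)F
A6 | alternative 3 | epoxy bromoalkene lactone | C=C(C)[C@H]1C[C@@]3(C(=O)O1)[C@]2(C)O[C@@H]2C=C(Br)C3(C)C
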